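A small charge of Q, 29 mM in the south-east run, gives 49 % of E at 3.00 min. The south run, charged with 43 mM, gives 47 % at that time. The gap of 2 percentage points equals the scatter of one reading, so I treat the two percent curves as one.

| setting | south | south-east | flask |
|---|---|---|---|
| Q | 43 mM | 29 mM | 43 mM |
| remark | the very flask that is asked about, followed so far | run made earlier |  |
| time |  |  | 8.0 min |

| run | time / min | E / % | X / % |
|---|---|---|---|
| south | 0.500 | 0 | 1 |
| south | 1.00 | 17 | 9 |
| south | 1.33 | 16 | 13 |
| south | 2.00 | 30 | 25 |
| south | 2.50 | 37 | 36 |
| south | 3.00 | 47 | 40 |
| south-east | 0.667 | 6 | 0 |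
| south-east | 1.00 | 14 | 5 |
| south-east | 1.33 | 19 | 5 |
| south-east | 2.50 | 40 | 28 |
| south-east | 3.00 | 49 | 36 |
| south-east | 5.00 | 73 | 56 |
| south-east | 8.00 | 87 | 72 |

(scatter of a reading: 2 percentage points)

- amounts and yields of E count X too
- given per volume of solution although it is solid: X

* E and X together at 8.0 min, in percent of the Q charged
* concentration of E in solution at 8.0 min, in percent of saturation

Work with what is not E, which is the charge minus the E column. In a first-order decay that fraction shrinks by the same factor in equal times, like the voltage on a discharging capacitor. Its logarithmic slope is your fall rate (the apparent first-order rate constant).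

There are two ways to get it. The south-east run falls from 51.0 % to 13.0 % between 3.00 min and 8.00 min, so the fall rate is 0.273 /min, a time constant of 3.66 min. Applied to the 53.0 % left in the south run at 3.00 min, it leaves 13.5 % at 8.0 min, so y is 86.5 %.

The south run can also stand alone. Its readings from 1.00 min to 3.00 min give 0.224 /min, which leaves 17.3 %, so y is 82.7 %.

The two part by 3.8 points. The south-east run over that same early window falls at 0.261 /min, faster than the south run. The south window is the suspect: the reckoning stretches it 2.50 times its own length, and the south-east window 1.00 times. I commit to the first way.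

The forecast puts E and X together at 85 %, lower than my figure, and E in solution at 105 % of saturation: “Extrapolating to 8 min leaves about 15% Q, so y ≈ 85%.”

The flask gives 84.6 % of E and X together, and E in solution at 101 % of saturation.

    Q → G (k = 3.39 × 10⁻⁴ /s)
    Q ⇌ L (K = 1.10, k = 0.00875 /s)
    X ⇌ E, rate k3*(cs3 - [E]) while solid is left; crystals form when [E] > cs3 (solubility = 3.20 mM, k = 0.749 /s)
    L → E (k = 0.0149 /s)
    G → Z (k = 0.00250 /s)

Run your fall rate on from there. At 8.0 min the flask has 15.4 % that is not E. The same flask left until 15 min gets 7.00 min more, and 0.273 /min cuts that fraction to 2.28 %, so E should reach 97.7 %. That neighbour holds 93.3 %. The gap is 4.4 points, and beside it the neighbour holds 4.53 % of Z, the other product. At 80.0 min the flask has Q at 0 %, E at 94.4 % and Z at 5.61 %.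

All runs are simulated on assumed constants, and the scatter is random.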